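Late in a run, once the nucleophile and the free base both stand at balance with the acid set free, the clock drops out of how the nucleophile is shared; test that on this flask.

electrophile 2.0 mM; free base 1.00 equiv; protonated nucleophile 1.05 equiv; time 40 s

    electrophile + nucleophile → acid set free + target (k1 = 3100 M⁻¹ s⁻¹)
    nucleophile + acid set free ⇌ protonated nucleophile, settled at all times (K2 = 1.4 × 10⁶ M⁻¹)
    acid set free + free base ⇌ salt of the base (K3 = 1.8 × 10⁵ M⁻¹, k3 = 620 M⁻¹ s⁻¹)
    2 electrophile → homo dimer (k4 = 41 M⁻¹ s⁻¹)
    electrophile + target → side product (k5 = 230 M⁻¹ s⁻¹)
    target → over-reaction product (k6 = 0.024 s⁻¹)

- in percentages every species weighs as the electrophile in it: one homo dimer or side product counts as two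
- two of one species on the left: rate k times its square, two consumed each time
- run time (flask): 40 s

- part of the electrophile that has reacted at 40 s
- share of the unused nucleophile that is free and not bound as protonated nucleophile, at 40 s

Divide the balance of the free base by that of the nucleophile, 1.8 × 10⁵ M⁻¹ over 1.4 × 10⁶ M⁻¹, and [acid set free] cancels. What remains is the hand-over constant (an exchange equilibrium constant), the odds at which free base takes acid from protonated nucleophile, 0.129:

  [nucleophile] / [protonated nucleophile] = hand-over constant × [free base] / [salt of the base]

  free share = odds / (one + odds)

Now turn the settings by hand. Give the run more time and you approach this balance, while acid still being made should hold the share beneath it. Change the electrophile with its equivalents held and the balance keeps its form, since the constant carries no concentration, though a smaller charge gets there later. More free base raises the odds, and more protonated nucleophile lowers them.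

For this flask, equal [free base] and [salt of the base] would give 11.4 %. Step 1 has a half-life for nucleophile of 0.11 s with the electrophile as charged, which is shorter than the run, and each turn uses a nucleophile and sets an acid free for the free base, so I expect [salt of the base] to pass [free base] and commit to a share below that. The homo dimer step by itself would leave 13.2 % of the electrophile at 40 s, so I put the reacted part above 86.8 %.

The forecast gave 99.9 % and 9 %, reasoning that “the base slowly strips acid from the remaining protonated nucleophile”; mine are a limit on each side, an expected one for the share, not its numbers.

The flask gives 99.6 % and 3.12 %. The free share was 1.50 % at 20.0 s, so it is still climbing. With the [free base] and [salt of the base] standing at 40 s, the hand-over constant gives a balance share of 5.74 %, which is more than the flask shows.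

In the neighbour flask charged with 0.50 mM of electrophile, the same reckoning gives 7.14 %. Its computed share is 1.87 %, further beneath its balance than the first flask.

The constants used here were drawn at random within sensible limits; the run is a simulation.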